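5.43 min is the number to carry: the half-life of mono adduct, read from its fall between 80.0 s and 120 s in the beta and alpha runs together. Treat it as a loose reading. The beta fall is 3.6 percentage points, and each reading scatters by 1 point.

| flask | substrate | partner | remark | time |
|---|---|---|---|---|
| beta | 0.13 M | 0.60 M | run made earlier |  |
| alpha | 0.10 M | 0.60 M | run made earlier |  |
| midnight | 0.20 M | 0.600 M |  | 10 min |
| winter | 0.20 M | 0.100 M |  | 10 min |
| summer | 0.20 M | 0.300 M |  | 10 min |

| run | time / s | mono adduct / % | substrate / % |
|---|---|---|---|
| beta | 20.0 | 34.8 | 13.7 |
| beta | 40.0 | 38.4 | 6.3 |
| beta | 60.0 | 41.8 | 2.8 |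
| beta | 80.0 | 42.4 | 0.9 |
| beta | 90.0 | 40.3 | 0 |
| beta | 120 | 38.8 | 0.6 |
| alpha | 10.0 | 28.0 | 31.5 |
| alpha | 15.0 | 32.5 | 17.9 |
| alpha | 25.0 | 38.0 | 9.1 |
| alpha | 40.0 | 40.3 | 4.3 |
| alpha | 80.0 | 40.9 | 2.5 |
| alpha | 120 | 37.7 | 0 |

(standard deviation of a reading: 1 percentage point)

- steps that have been proposed: substrate <-> dormant form; partner + mono adduct -> double product + by-product; mono adduct <-> isomer of the product; partner + other mono adduct -> double product + by-product; substrate + partner -> mono adduct + by-product; substrate + partner -> other mono adduct + by-product

1. which of these holds the largest part of the substrate at the end of midnight (mono adduct / double product / substrate / other mono adduct)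
2. which of these holds the largest part of the substrate at the end of winter (mono adduct / double product / substrate / other mono adduct)
3. which of these holds the largest part of the substrate at the end of summer (mono adduct / double product / substrate / other mono adduct)
4. how much mono adduct is there at the end of winter, in percent of the substrate charged

Both runs had 0.60 M of partner, so they cannot show whether partner takes part in this fall. Commit to the step that needs none, mono adduct to isomer of the product, and draw the mono adduct curve of winter.

Start with the slope. The first alpha reading gives 0.193 /M/s for substrate with partner, taken as first order in each. Mono adduct there is 40.9% of the substrate consumed. So the starting tangent in winter gains 7.89% of the charge in 10.0 s.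

Next find the level. Partner is the limiting reagent in winter, 0.100 M against 0.20 M, so the rise bends towards 20.4%. The tangent meets that level at one partner lifetime, 26.0 s. Put the knee at 3 lifetimes, 1.30 min, well before the end.

Now count. From the knee to 10 min lie 1.60 half-lives, so my figure for winter is 6.73%.

The forecast names double product, substrate and other mono adduct for midnight, winter and summer and gives 18% of mono adduct in winter, saying “partner is limiting and exhausted”.

The flask gives double product, substrate and double product, with 8.97% of mono adduct in winter, 2.2 points above my count.

    substrate ⇌ dormant form (K = 0.930, k = 2.00 /min)
    partner + mono adduct → double product + by-product (k = 0.0880 /M/min)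
    mono adduct ⇌ isomer of the product (K = 9.10, k = 0.120 /min)
    partner + other mono adduct → double product + by-product (k = 2.90 /M/min)
    substrate + partner → mono adduct + by-product (k = 5.10 /M/min)
    substrate + partner → other mono adduct + by-product (k = 4.70 /M/min)

The same count for the neighbour of winter charged with 0.12 M of substrate gives 12.5%, against its 14.7%. Winter is not at rest at 10 min, though partner stands at 0.0850% of its charge. From 10 min to 100 min, substrate goes from 27.9% to 27.9%, other mono adduct from 18.4% to 18.4%, and double product from 3.85% to 3.86%. Isomer of the product climbs from 14.9% to 21.5%. Those extra minutes are 16.6 read half-lives, yet mono adduct in winter still stands at 2.37%.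

The earlier runs and the new flask were computed on assumed constants; the scatter is artificial.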